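**Plan**
Retrosynthesis: the lactone bond O2–C1 is opened to a hydroxy methyl ester. Ring A is then cut at C8–C8a and C4a–C5 into an alk-2-ynoate and a 1,1,3-trioxygenated butadiene. The ynoate is cut at C4–C4a (methyl propiolate plus a terminal epoxide) and the side chain at C1'–C2' (epichlorohydrin plus a C10 Grignard reagent).
Forward: the chain is joined first (C10 unit, C3 epoxide unit, propiolate). Ring A is then built by [4+2] cycloaddition and loss of methanol. Ring B, the lactone, closes last when the silyl ethers come off.
Enabling feature: in ring A the carboxyl carbon C1 sits on C8a, between the free C8–OH and the alkyl-bearing C4a, with the methoxy group on C6 para to C8a. A 1,1,3-trioxygenated diene lays down exactly this pattern across an alkynoate whose β-carbon becomes C4a.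
Stereochemistry: the only stereocentre, C3 (R), comes from (R)-epichlorohydrin; its C–O bond is never broken.

Key step: step 8

Remark: positions are numbered as in isochroman-1-one (C1 lactone carbonyl, O2, C3, C4, C4a, C5 to C8, C8a). The ketene acetal geometry of the silyloxy diene is left undefined, because that carbon ends as aromatic C8.

**Route**

Step 1
Reactants: 1 10-bromodecan-1-ol
Product: 2 (10-bromodecyloxy)(tert-butyl)dimethylsilane
Conditions: TBSCl, imidazole, CH2Cl2, 0 °C → rt
Reagents that add atoms: tert-butyldimethylsilyl chloride (TBSCl), CC(C)(C)[Si](C)(C)Cl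
Why: Silyl ether formation at a primary alcohol with imidazole as base masks the hydroxyl so that the bromide can be turned into a Grignard reagent.

Step 2
Reactants: 2 (10-bromodecyloxy)(tert-butyl)dimethylsilane; 3 (R)-epichlorohydrin
Product: 5 (R)-13-(tert-butyldimethylsilyloxy)-1-chlorotridecan-2-ol, via Grignard reagent 4 (not isolated)
Conditions: Mg, I2 (cat.), THF, 40 °C; then 3, CuI (10 mol %), THF, −40 → 0 °C; aq. NH4Cl
Reagents that add atoms: none
Why: CuI-catalysed Grignard opening of an epihalohydrin is an SN2 attack at the unsubstituted epoxide carbon that outpaces chloride displacement, so the stereocentre of 3 is not a reacting atom and is carried over as the (R)-chlorohydrin.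

Step 3
Reactants: 5 (R)-13-(tert-butyldimethylsilyloxy)-1-chlorotridecan-2-ol
Product: 6 (R)-2-[11-(tert-butyldimethylsilyloxy)undecyl]oxirane
Conditions: K2CO3, MeOH, rt
Reagents that add atoms: none
Why: Intramolecular Williamson displacement of the primary chloride by the neighbouring alkoxide closes the epoxide at CH2, so the carbinol configuration is retained and the silyl ether is inert to the mild base.

Step 4
Reactants: 6 (R)-2-[11-(tert-butyldimethylsilyloxy)undecyl]oxirane; 7 methyl propiolate
Product: 9 methyl (R)-16-(tert-butyldimethylsilyloxy)-5-hydroxyhexadec-2-ynoate, via methyl 3-lithiopropiolate 8 (not isolated)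
Conditions: 7, n-BuLi, THF, −78 °C; BF3·OEt2, then 6, −78 °C; H2O
Reagents that add atoms: none
Why: In this Yamaguchi–Hirao alkynylation BF3 activates the terminal epoxide so that the weakly nucleophilic lithium acetylide 8 opens it at the CH2 carbon at −78 °C, leaving the stereocentre and the ester untouched.

Step 5
Reactants: 9 methyl (R)-16-(tert-butyldimethylsilyloxy)-5-hydroxyhexadec-2-ynoate
Product: 10 methyl (R)-16-(tert-butyldimethylsilyloxy)-5-(triethylsilyloxy)hexadec-2-ynoate
Conditions: Et3SiCl, imidazole, CH2Cl2, 0 °C → rt
Reagents that add atoms: chlorotriethylsilane (Et3SiCl), CC[Si](CC)(CC)Cl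
Why: Silylation of the secondary alcohol removes the only protic group that could protonate or desilylate the ketene acetal diene, and the triethylsilyl ether falls off later under the same acid as the primary silyl ether.

Step 6
Reactants: 11 methyl acetoacetate
Product: 13 methyl (E)-3-methoxybut-2-enoate, via methyl 3,3-dimethoxybutanoate 12 (not isolated)
Conditions: HC(OMe)3, H2SO4 (cat.), MeOH, rt; then distillation
Reagents that add atoms: trimethyl orthoformate, COC(OC)OC
Why: Acid-catalysed ketalisation of the ketone by the orthoester followed by elimination of methanol on distillation gives the conjugated (E)-β-methoxy enoate, a standard enol ether formation of β-keto esters.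

Step 7
Reactants: 13 methyl (E)-3-methoxybut-2-enoate
Product: 15 1,3-dimethoxy-1-(trimethylsilyloxy)buta-1,3-diene, via lithium dienolate 14 (not isolated)
Conditions: LiN(i-Pr)2, THF, −78 °C; Me3SiCl, −78 °C → rt
Reagents that add atoms: chlorotrimethylsilane (Me3SiCl), C[Si](C)(C)Cl
Why: γ-Deprotonation of the vinylogous ester gives the extended enolate, which is silylated on oxygen to the silyl ketene acetal diene (silyl dienol ether formation); the diene is distilled and used at once.

Step 8
Reactants: 10 methyl (R)-16-(tert-butyldimethylsilyloxy)-5-(triethylsilyloxy)hexadec-2-ynoate; 15 1,3-dimethoxy-1-(trimethylsilyloxy)buta-1,3-diene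
Product: 18 methyl (R)-2-[13-(tert-butyldimethylsilyloxy)-2-(triethylsilyloxy)tridecyl]-6-hydroxy-4-methoxybenzoate, via cyclohexadiene cycloadduct 16 (not isolated), via aryl trimethylsilyl ether 17 (not isolated)
Conditions: 15 (3 equiv), toluene, 120 °C, sealed tube; then K2CO3 (cat.), MeOH, 0 °C
Reagents that add atoms: none
Why: This is a thermal normal-demand Diels–Alder reaction between the electron-rich ketene acetal diene and the acetylenic ester, concerted but asynchronous, in which the diene CH2 terminus bonds first to the ynoate β-carbon (C4a–C5) and the ketene acetal carbon closes onto the α-carbon (C8–C8a). The closest known reaction type is the benzannulation of 1,1,3-trioxygenated butadienes with alkynoates, which gives 4-methoxysalicylates after loss of methanol. Ring A closes as a six-membered carbocycle by intermolecular [4+2] cycloaddition; the mixed ketal of cyclohexa-1,4-diene 16 then ionises and loses methanol to give the aromatic silyl ether 17, and brief methanolysis frees the phenol, which is held by a hydrogen bond to the ester. No stereocentre is set, since the ketal carbon of 16 forms without control and becomes sp2, while the carbinol centre, two atoms from the reacting alkyne, is untouched. The selectivity needed is regiochemical, and it is secured by the matched polarisation of the partners (largest HOMO coefficient on the diene CH2, largest LUMO coefficient on the ynoate β-carbon), which puts the ester carbon next to the silyloxy carbon and the methoxy group para to it. The alkyne supplies the arene oxidation level without an oxidant, and the neutral aprotic conditions with both hydroxyls silylated keep the diene from being protonated.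

Step 9
Reactants: 18 methyl (R)-2-[13-(tert-butyldimethylsilyloxy)-2-(triethylsilyloxy)tridecyl]-6-hydroxy-4-methoxybenzoate
Product: 20 (R)-8-hydroxy-3-(11-hydroxyundecyl)-6-methoxyisochroman-1-one, via dihydroxy ester 19 (not isolated)
Conditions: TsOH·H2O (cat.), MeOH, rt; then toluene, 80 °C
Reagents that add atoms: none
Why: Acid-catalysed methanolysis removes both silyl ethers, and the freed C3 hydroxyl then closes the six-membered lactone onto the neighbouring methyl ester by intramolecular transesterification, driven by loss of methanol in toluene, with the C3–O bond and hence the configuration untouched.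

**Compound list**
1 | 10-bromodecan-1-ol | OCCCCCCCCCCBr | starting material
2 | (10-bromodecyloxy)(tert-butyl)dimethylsilane | CC(C)(C)[Si](C)(C)OCCCCCCCCCCBr | intermediate
3 | (R)-epichlorohydrin, (R)-2-(chloromethyl)oxirane | ClC[C@H]1CO1 | starting material
4 | [10-(tert-butyldimethylsilyloxy)decyl]magnesium bromide | CC(C)(C)[Si](C)(C)OCCCCCCCCCC[Mg]Br | intermediate
5 | (R)-13-(tert-butyldimethylsilyloxy)-1-chlorotridecan-2-ol | ClC[C@H](O)CCCCCCCCCCCO[Si](C)(C)C(C)(C)C | intermediate
6 | (R)-2-[11-(tert-butyldimethylsilyloxy)undecyl]oxirane | CC(C)(C)[Si](C)(C)OCCCCCCCCCCC[C@@H]1CO1 | intermediate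
7 | methyl propiolate | C#CC(=O)OC | starting material
8 | methyl 3-lithiopropiolate | [Li]C#CC(=O)OC | intermediate
9 | methyl (R)-16-(tert-butyldimethylsilyloxy)-5-hydroxyhexadec-2-ynoate | COC(=O)C#CC[C@H](O)CCCCCCCCCCCO[Si](C)(C)C(C)(C)C | intermediate
10 | methyl (R)-16-(tert-butyldimethylsilyloxy)-5-(triethylsilyloxy)hexadec-2-ynoate | COC(=O)C#CC[C@@H](CCCCCCCCCCCO[Si](C)(C)C(C)(C)C)O[Si](CC)(CC)CC | intermediate
11 | methyl acetoacetate | CC(=O)CC(=O)OC | starting material
12 | methyl 3,3-dimethoxybutanoate | COC(C)(OC)CC(=O)OC | intermediate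
13 | methyl (E)-3-methoxybut-2-enoate | CO/C(C)=C/C(=O)OC | intermediate
14 | lithium 1,3-dimethoxybuta-1,3-dien-1-olate | [Li]OC(OC)=CC(=C)OC | intermediate
15 | 1,3-dimethoxy-1-(trimethylsilyloxy)buta-1,3-diene | COC(=C)C=C(OC)O[Si](C)(C)C | intermediate
16 | methyl 2-[(R)-13-(tert-butyldimethylsilyloxy)-2-(triethylsilyloxy)tridecyl]-4,6-dimethoxy-6-(trimethylsilyloxy)cyclohexa-1,4-diene-1-carboxylate (both configurations at C6) | COC(=O)C1=C(C[C@@H](CCCCCCCCCCCO[Si](C)(C)C(C)(C)C)O[Si](CC)(CC)CC)CC(OC)=CC1(OC)O[Si](C)(C)C | intermediate
17 | methyl (R)-2-[13-(tert-butyldimethylsilyloxy)-2-(triethylsilyloxy)tridecyl]-4-methoxy-6-(trimethylsilyloxy)benzoate | COC(=O)c1c(O[Si](C)(C)C)cc(OC)cc1C[C@@H](CCCCCCCCCCCO[Si](C)(C)C(C)(C)C)O[Si](CC)(CC)CC | intermediate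
18 | methyl (R)-2-[13-(tert-butyldimethylsilyloxy)-2-(triethylsilyloxy)tridecyl]-6-hydroxy-4-methoxybenzoate | COC(=O)c1c(O)cc(OC)cc1C[C@@H](CCCCCCCCCCCO[Si](C)(C)C(C)(C)C)O[Si](CC)(CC)CC | intermediate
19 | methyl (R)-2-(2,13-dihydroxytridecyl)-6-hydroxy-4-methoxybenzoate | COC(=O)c1c(O)cc(OC)cc1C[C@H](O)CCCCCCCCCCCO | intermediate
20 | (R)-8-hydroxy-3-(11-hydroxyundecyl)-6-methoxyisochroman-1-one | COc1cc(O)c2c(c1)C[C@@H](CCCCCCCCCCCO)OC2=O | target

**Count**
Total: 9 steps. Longest linear sequence: 7 steps (steps 1, 2, 3, 4, 5, 8, 9) from 10-bromodecan-1-ol; the diene arm (steps 6 and 7) is convergent.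

**Steps most likely to fail**

Step 8. The mono-activated alkyne may add slowly, so thermal decay of the acyclic ketene acetal diene (hydrolysis by traces of water, silyl migration, oligomerisation) can outrun the cycloaddition. The ketal of the adduct may also collapse by loss of silanol instead of methanol, which would leave a methyl ether on C8. The fallback keeps the same two ring bonds but aromatises by cycloreversion, and it sets out from 10. Commercial dimedone (5,5-dimethylcyclohexane-1,3-dione) would be silylated with HN(SiMe3)2 and catalytic imidazole to 5,5-dimethyl-3-(trimethylsilyloxy)cyclohex-2-en-1-one F1. LiN(i-Pr)2 and then Me3SiCl in THF at −78 °C would give 5,5-dimethyl-1,3-bis(trimethylsilyloxy)cyclohexa-1,3-diene F2, a diene locked s-cis and sturdier to heat. Heating 10 with F2 in toluene at 140 °C should give the bicyclo[2.2.2]octa-2,5-diene adduct F3, which at that temperature should expel isobutene (Alder–Rickert cycloreversion) to give the aryl bis(trimethylsilyl) ether F4. K2CO3 in MeOH would free methyl (R)-2-[13-(tert-butyldimethylsilyloxy)-2-(triethylsilyloxy)tridecyl]-4,6-dihydroxybenzoate F5. MeI (1 equiv) with K2CO3 in acetone should methylate only the hydroxyl para to the ester, which is not tied up in the hydrogen bond to the carbonyl. This gives 18, where the route is rejoined before step 9.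

Step 4. The lithiated propiolate decomposes on slight warming, and BF3 can cause rearrangement of the epoxide, its opening by fluoride or THF, or partial loss of the silyl ether, so conversion may stall. The fallback brings in the acetylide first and the ester carbon later, and it sets out from 6. LiC≡CH·H2N(CH2)2NH2 in DMSO at rt should open the epoxide at its CH2 carbon without a Lewis acid to give (R)-15-(tert-butyldimethylsilyloxy)pentadec-1-yn-4-ol F6. Et3SiCl and imidazole would give (R)-15-(tert-butyldimethylsilyloxy)-4-(triethylsilyloxy)pentadec-1-yne F7. n-BuLi in THF at −78 °C would give [(R)-15-(tert-butyldimethylsilyloxy)-4-(triethylsilyloxy)pentadec-1-yn-1-yl]lithium F8, and methyl chloroformate should acylate it at carbon to give 10, where the route is rejoined before step 8.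

Step 9. The ester is deactivated by the hydrogen bond from the C8 phenol, so ring closure may stay incomplete. Forcing acid and heat while the primary alcohol is free invites intermolecular transesterification to oligomers. Saponification is no remedy, because the 2,4-dioxygenated benzoic acid would be prone to decarboxylation. The fallback closes the ring stepwise under base with the primary hydroxyl still masked, and it sets out from 18. Pyridinium p-toluenesulfonate in MeOH at 0 °C should cleave only the triethylsilyl ether to give methyl (R)-2-[13-(tert-butyldimethylsilyloxy)-2-hydroxytridecyl]-6-hydroxy-4-methoxybenzoate F9. NaH (2.2 equiv) in THF would form the secondary alkoxide, which should close onto the ester to give (R)-3-[11-(tert-butyldimethylsilyloxy)undecyl]-8-hydroxy-6-methoxyisochroman-1-one F10. Aqueous HF in MeCN would then remove the last silyl group and give 20, the target.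

**Further compounds**
F1 | step 8 | 5,5-dimethyl-3-(trimethylsilyloxy)cyclohex-2-en-1-one | C[Si](C)(C)OC1=CC(=O)CC(C)(C)C1
F2 | step 8 | 5,5-dimethyl-1,3-bis(trimethylsilyloxy)cyclohexa-1,3-diene | C[Si](C)(C)OC1=CC(O[Si](C)(C)C)=CC(C)(C)C1
F3 | step 8 | methyl 3-[(R)-13-(tert-butyldimethylsilyloxy)-2-(triethylsilyloxy)tridecyl]-8,8-dimethyl-1,5-bis(trimethylsilyloxy)bicyclo[2.2.2]octa-2,5-diene-2-carboxylate | COC(=O)C1=C(C[C@@H](CCCCCCCCCCCO[Si](C)(C)C(C)(C)C)O[Si](CC)(CC)CC)C2C(O[Si](C)(C)C)=CC1(O[Si](C)(C)C)CC2(C)C
F4 | step 8 | methyl (R)-2-[13-(tert-butyldimethylsilyloxy)-2-(triethylsilyloxy)tridecyl]-4,6-bis(trimethylsilyloxy)benzoate | COC(=O)c1c(O[Si](C)(C)C)cc(O[Si](C)(C)C)cc1C[C@@H](CCCCCCCCCCCO[Si](C)(C)C(C)(C)C)O[Si](CC)(CC)CC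
F5 | step 8 | methyl (R)-2-[13-(tert-butyldimethylsilyloxy)-2-(triethylsilyloxy)tridecyl]-4,6-dihydroxybenzoate | COC(=O)c1c(O)cc(O)cc1C[C@@H](CCCCCCCCCCCO[Si](C)(C)C(C)(C)C)O[Si](CC)(CC)CC
F6 | step 4 | (R)-15-(tert-butyldimethylsilyloxy)pentadec-1-yn-4-ol | C#CC[C@H](O)CCCCCCCCCCCO[Si](C)(C)C(C)(C)C
F7 | step 4 | (R)-15-(tert-butyldimethylsilyloxy)-4-(triethylsilyloxy)pentadec-1-yne | C#CC[C@@H](CCCCCCCCCCCO[Si](C)(C)C(C)(C)C)O[Si](CC)(CC)CC
F8 | step 4 | [(R)-15-(tert-butyldimethylsilyloxy)-4-(triethylsilyloxy)pentadec-1-yn-1-yl]lithium | [Li]C#CC[C@@H](CCCCCCCCCCCO[Si](C)(C)C(C)(C)C)O[Si](CC)(CC)CC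
F9 | step 9 | methyl (R)-2-[13-(tert-butyldimethylsilyloxy)-2-hydroxytridecyl]-6-hydroxy-4-methoxybenzoate | COC(=O)c1c(O)cc(OC)cc1C[C@H](O)CCCCCCCCCCCO[Si](C)(C)C(C)(C)C
F10 | step 9 | (R)-3-[11-(tert-butyldimethylsilyloxy)undecyl]-8-hydroxy-6-methoxyisochroman-1-one | COc1cc(O)c2c(c1)C[C@@H](CCCCCCCCCCCO[Si](C)(C)C(C)(C)C)OC2=O
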